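## Structural features

The target is a monocyclic diterpenoid built on a cyclonona-3,6-diene (ring atoms C1–C9). It carries an acetoxy group on C1, a methyl group on C3, formyl groups on C7 and C8, and on C9 a (2R)-6-methylhept-5-en-2-yl chain whose first carbon is called C10 here. Four stereocentres stand in a row (C1, C9 and C8 in the ring, C10 in the chain), all R, so each must be set next to an existing one. Both ring olefins are cis within the ring: C3=C4 is a Z trisubstituted olefin, and C6=C7 has C5 and C8 on the same side (E by the sequence rule because of the formyl group). The fragile region is C5–C8: C8–H is α to one formyl group and γ to the C6=C7–CHO enal, and the C5 methylene is doubly allylic and vinylogously acidic. Base can therefore epimerise C8 or move the skipped diene into conjugation, and the acetate is base-labile as well. The real difficulty is the nine-membered carbocycle itself (transannular strain, poor entropy of closure), together with control of C1 relative to C9. The key step exploits the unit C1(O)–C2–C3(CH3)=C4: a homoallylic alcohol with a Z trisubstituted olefin is the retron of an α-substituted 2-methylallyl boronate (boron on C4) adding to a C1 aldehyde, and the α-substituent, C5, is here part of the ring.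

## Logic of the disconnections

**27 ⇒ 26 ⇒ 25 ⇒ 24.** No skeletal bond is cut. The two formyl groups are taken back to hydroxymethyl groups, these to silyl ethers, and the acetate to the free C1 carbinol. The enedial is the most sensitive motif and is therefore made last, so every earlier compound carries robust ethers. The demand on the forward direction is that both alcohols of 26 are oxidised in one operation, so that no lactol can intercept a half-oxidised compound, and that C8 is not epimerised.

**24 ⇒ 22.** The C1–C2 bond is cut, the C3=C4 bond moves to C2=C3 and boron is placed on C4. This opens the ring to an acyclic chain. The forward step must close a nine-membered ring by allyl transfer, give the Z olefin and relay the C4 configuration to C1.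

**22 ⇒ 21 ⇒ 17 + 18.** The C1 formyl group is masked as a dimethyl acetal, and the C3–C4 and C4–B bonds are cut together, leading to a primary C4 carbamate and a three-carbon alkenyl boronate. The boronate then enters one step before the aldehyde is released, on a substrate with no electrophile, and its configuration is set by an external chiral base, not by the remote centres C8–C10. This avoids any β,γ-unsaturated aldehyde or skipped diene next to a carbonyl on the way to 22. The forward step requires that acetal and silyl ethers tolerate an alkyllithium, and that the boronate later survives mild acetal hydrolysis.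

**17 ⇒ 16 ⇒ 15 ⇒ 14 ⇒ 12.** These are functional-group changes only: silyl ethers from a diol, the diol from a lactone joining the C7 carbonyl and the C8 CH2O, and the acetal from an aldehyde that comes from a hydrazone. The lactone is the device that fixes the C6=C7 geometry, because its preferred exocyclic E olefin is the one with C5 cis to C8. The hydrazone is exchanged for the acetal at the lactone stage, where nothing acid-labile is present.

**12 ⇒ 10 ⇒ 6 + 7 + 3.** C6=C7 is cut as an aldol condensation and C8–C9 as a conjugate addition, giving three simple pieces joined in one flask. The forward step must set C9 by the auxiliary on the donor, and set C8 by the relative approach of donor and acceptor. That second element is the less secure of the two.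

**6 ⇒ 4 + 5 and 3 ⇒ 2 ⇒ 1.** A C=N condensation and a carbamoylation/oxidation remain. C10 is bought with 4. The auxiliary must be the R antipode (5): an azaenolate of the S antipode accepts electrophiles on the face that would give the C9 epimer.

## Other disconnections considered

**Alternative 1:** The ring would be cut at C1–C9, with the lactone C–O bond on the C8 carboxyl formed in the same operation. SmI2 (divalent samarium) would reduce the formyl group of the acyclic dialkylidenesuccinate A1 to a ketyl that adds to C9; protonation at C8 and acylation of the C1 alkoxide would leave the lactone-bridged cyclononadiene A2.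
- In its favour: A1 has only the C10 stereocentre and could be made in few steps, one operation would create the ring and C1, C8 and C9, and C7 and C8 arrive at the carboxyl level, already differentiated.
- Against it: ketyl–olefin closures to nine-membered rings have little support and compete with pinacol coupling and with reduction of the aldehyde or the diene diester. The three new centres would be steered only by C10 and by the lactone bridge, with nothing that fixes C9 relative to C10. A1 contains a β,γ-unsaturated aldehyde. Reducing the lactone of A2 frees the C1 hydroxyl beside a primary one, which must then be told apart.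
- Comparison: on step count up to the ring Alternative 1 is the better, and on redox economy at C7/C8 it is at least equal. On mechanism and on control of C9/C10 the chosen plan is stronger, since a closed chair relays a reagent-set centre.

**Alternative 2:** C1 and C6 are joined as a tetrasubstituted olefin, so the nine-membered ring becomes the perimeter of the 4,7-dihydroindane A3. Ozone (or epoxidation and H5IO6) would cleave only that most electron-rich olefin to the (Z)-cyclononene-1,6-dione A4.
- In its favour: no medium-ring closure is needed at all, and on that point this plan is better than the chosen one. The Z C3=C4 bond is inherited from the six-membered ring, and Birch reduction and oxidative cleavage are robust.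
- Against it: A3 needs three contiguous centres on a cyclopentane plus C10, and the side-chain olefin must be carried as an acetal and rebuilt. A4 has two ketones, each β,γ to C3=C4 and 1,6 to each other, so conjugation and transannular aldol reaction threaten. The C6 carbonyl must become the C6=C7 olefin by enolisation toward C7, not toward the more acidic C5, which also erases the C7 centre. C1 must be reduced under substrate control.
- Comparison: ring formation is more reliable, but step economy is clearly worse and stereocontrol at C1 is weaker.

**Alternative 3:** The cut is C8–C9, made by a [3,3] shift. Heating the 2-alkylidene-7-alkenyl oxepine A5 would pass through the chair C9=C1–O–C6–C7=C8 and give the cyclononadienone A6.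
- In its favour: the ring forms in a unimolecular concerted step without high dilution, which is better than the chosen plan. C8 and C9 would be set together by two olefin geometries. Reduction of A6 would meet the chosen route at 24, so the end game is equal.
- Against it: A5 needs an E-selective alkylidenation of a seven-membered lactone and a C6 centre bearing a trisubstituted alkenyl group. Ring-enlarging Claisen shifts can switch between chair and boat. A6 is a β,γ-unsaturated ketone with an epimerisable C9, and its reduction sets C1 by substrate control, where the chosen plan derives C1 from C4.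
- Comparison: step economy is about equal; the weaker points are the C1 configuration and access to A5.

Key step: step 12

Remark: ring locants C1–C10 of the target are used for every intermediate; with this numbering C8, C9 and C10 are R in all isolated intermediates.

Assumption: the lithium azaenolate of an aldehyde RAMP hydrazone is taken to accept a Michael acceptor on the same face on which it accepts alkyl halides; on that basis the (R)-auxiliary leads to 9R.

## Route

Step 1
Reactants: 1 propane-1,3-diol
Product: 2 3-hydroxypropyl N,N-diisopropylcarbamate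
Conditions: NaH (1 equiv), THF, 0 °C; iPr2NC(O)Cl (1 equiv), 0 °C to rt; 1 in threefold excess
Reagents that add atoms: N,N-diisopropylcarbamoyl chloride, CC(C)N(C(C)C)C(Cl)=O
Why: O-Carbamoylation of the mono-sodium alkoxide; the excess of the symmetrical diol should make the monocarbamate the main product, and the carbamate is the directing and leaving group needed in step 10.

Step 2
Reactants: 2 3-hydroxypropyl N,N-diisopropylcarbamate
Product: 3 3-oxopropyl N,N-diisopropylcarbamate
Conditions: TEMPO (10 mol%), PhI(OAc)2, CH2Cl2, rt
Reagents that add atoms: none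
Why: Oxoammonium (TEMPO) oxidation of a primary alcohol under non-basic conditions, so that the β-carbamoyloxy aldehyde should not eliminate to acrolein; 3 is used without storage.

Step 3
Reactants: 4 (R)-citronellal; 5 RAMP, (R)-1-amino-2-(methoxymethyl)pyrrolidine
Product: 6 (E)-RAMP hydrazone of (R)-citronellal
Conditions: CH2Cl2, MgSO4, 0 °C to rt
Reagents that add atoms: none
Why: Hydrazone condensation; the E isomer should form for steric reasons and the C10 centre of 4 is not touched.

Step 4
Reactants: 6 (E)-RAMP hydrazone of (R)-citronellal; 7 furan-2(5H)-one; 3 3-oxopropyl N,N-diisopropylcarbamate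
Product: 10 Michael–aldol adduct (8R,9R,10R; β-hydroxy γ-lactone with the hydrazone at C1; C6/C7 mixture), via lithium azaenolate 8 (not isolated), via lithium lactone enolate 9 (not isolated)
Conditions: LiN(iPr)2, THF, 0 °C; 7, −100 to −78 °C; 3, −78 °C; AcOH, −78 °C
Reagents that add atoms: none
Why: Hydrazone azaenolate Michael addition to a butenolide followed by aldol trapping of the lactone enolate (tandem conjugate addition–aldol). Azaenolate 8 (E C=C, Z C–N, lithium held by the methoxy group) should take the acceptor on the face that gives 9R, and 8R is expected from an open synclinal approach in which the branched C10 group lies over the unsubstituted side of the butenolide, away from the ring CH2O. C6 and C7 form as mixtures and disappear in step 5.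

Step 5
Reactants: 10 Michael–aldol adduct
Product: 12 (E)-α-alkylidene lactone (8R,9R,10R; C5 cis to C8; hydrazone at C1), via mesylate 11 (not isolated)
Conditions: MsCl, Et3N, CH2Cl2, −20 °C; DBU, 0 °C
Reagents that add atoms: none
Why: Mesylation and E1cB elimination (aldol condensation); the exocyclic olefin should settle as the E isomer, with C5 anti to the lactone carbonyl and hence cis to C8, as is usual for α-alkylidene-β-substituted butyrolactones. Short contact with DBU at 0 °C should limit γ-deprotonation.

Step 6
Reactants: 12 (E)-α-alkylidene lactone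
Product: 14 C1 aldehyde of the (E)-alkylidene lactone (8R,9R,10R), via hydrazonium iodide 13 (not isolated)
Conditions: MeI, 60 °C; then 3 N HCl, n-pentane, rt (two phases)
Reagents that add atoms: water, O
Why: Quaternisation of the amino nitrogen followed by two-phase acid hydrolysis of the hydrazonium salt; the aldehyde meets no base, so C9 should keep its configuration, and ozone is excluded by the olefins. Lactone, carbamate and olefins are stable to these conditions.

Step 7
Reactants: 14 C1 aldehyde of the (E)-alkylidene lactone
Product: 15 C1 dimethyl acetal of the (E)-alkylidene lactone (8R,9R,10R)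
Conditions: HC(OMe)3, MeOH, PPTS (cat.), rt
Reagents that add atoms: trimethyl orthoformate, COC(OC)OC; methanol, CO
Why: Acid-catalysed acetalisation; the dimethyl acetal is inert to hydride and alkyllithium and can later be removed under conditions that spare silyl ethers and a boronate.

Step 8
Reactants: 15 C1 dimethyl acetal of the (E)-alkylidene lactone
Product: 16 allylic 1,4-diol (8R,9R,10R; CH2OH on C7 and C8; C4 carbamate; C1 acetal)
Conditions: iBu2AlH (4 equiv), CH2Cl2, −78 to −40 °C; aq. KNaC4H4O6
Reagents that add atoms: none
Why: 1,2-Reduction of the conjugated lactone to the diol by iBu2AlH; at −40 °C the hindered carbamate and the acetal should remain. Crude 16 is silylated at once, because acid would cyclise the C8 hydroxymethyl group onto the acetal.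

Step 9
Reactants: 16 allylic 1,4-diol
Product: 17 bis(tert-butyldimethylsilyl) ether (8R,9R,10R; C4 carbamate; C1 acetal)
Conditions: TBSCl, imidazole, DMF, rt
Reagents that add atoms: tert-butyldimethylsilyl chloride, CC(C)(C)[Si](C)(C)Cl
Why: Silylation of two primary alcohols under basic conditions.

Step 10
Reactants: 17 bis(tert-butyldimethylsilyl) ether; 18 isopropenylboronic acid pinacol ester
Product: 21 (4R)-allylboronate dimethyl acetal (4R,8R,9R,10R), via α-lithiated carbamate 19 (not isolated), via lithium boronate complex 20 (not isolated)
Conditions: sBuLi, (−)-sparteine, Et2O, −78 °C, 5 h; 18, −78 °C; MgBr2·OEt2, −78 to 35 °C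
Reagents that add atoms: none
Why: Sparteine-mediated asymmetric α-lithiation of a primary carbamate, borylation with retention and 1,2-metallate rearrangement with inversion (lithiation–borylation). (−)-Sparteine removes the pro-S hydrogen at C4, so migration of the isopropenyl group anti to the carbamate should give the 4R α-substituted allylboronate. C4 is thus set by the reagent and not by the distant centres C8–C10.

Step 11
Reactants: 21 (4R)-allylboronate dimethyl acetal
Product: 22 (4R)-ω-formyl allylboronate (4R,8R,9R,10R; Bpin on C4; CH2OTBS on C7 and C8)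
Conditions: SiO2, 10% aq. (CO2H)2, CH2Cl2 (0.01 M), 0 °C to rt; filtration
Reagents that add atoms: water, O
Why: Mild heterogeneous acetal hydrolysis; primary silyl ethers and the pinacol boronate should survive wet acidic SiO2. 22 is kept cold and dilute and carried on at once.

Step 12
Reactants: 22 (4R)-ω-formyl allylboronate
Product: 24 cyclononadienol (1R,8R,9R,10R; 3Z; free C1 hydroxyl; bis-TBS ether), via borate ester 23 (not isolated)
Conditions: PhMe (0.002 M), 80 °C; then aq. NaHCO3
Reagents that add atoms: none
Why: Proposed new method: boron binds the C1 carbonyl oxygen and the allyl unit is transferred through a closed six-membered chair (B, O, C1, C2, C3, C4) in an SE2′ sense, so that C2 bonds to C1, the C3=C4 bond forms and boron ends on oxygen as borate 23, which is hydrolysed on work-up. The closest known reactions are thermal intramolecular allylborations of ω-formyl allylboronates that close five- to seven-membered rings, and Z-selective intermolecular additions of α-substituted 2-methylallyl pinacol boronates to aldehydes; the nine-membered closure itself has no precedent. The ring closes in a 9-exo-trig sense at the carbonyl carbon, and the former allyl unit ends inside the ring. The new C1 centre is controlled by the 4R boronate: with C5 axial on C4 and the C9 branch equatorial on C1, the chair delivers the 1R carbinol. The step needs Z geometry at C3=C4, which is secured three ways: axial C5 avoids the pinacol oxygens, it avoids allylic strain with the C3 methyl group, and the alternative (C5 equatorial) would have to place an E olefin in a nine-membered ring that already holds a cis olefin. The cis C6=C7 bond and the vicinal branching at C8/C9 hold the chain ends close, and high dilution suppresses intermolecular allyl transfer. Reagent control from C4 is expected to outweigh the intrinsic facial bias of the α-branched aldehyde.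

Step 13
Reactants: 24 cyclononadienol
Product: 25 C1 acetate (1R,8R,9R,10R; bis-TBS ether)
Conditions: Ac2O, DMAP (cat.), pyridine, CH2Cl2, rt
Reagents that add atoms: acetic anhydride, CC(=O)OC(C)=O
Why: DMAP-catalysed acylation of the hindered secondary alcohol.

Step 14
Reactants: 25 C1 acetate
Product: 26 acetoxy diol (1R,8R,9R,10R; CH2OH on C7 and C8)
Conditions: HF·pyridine, pyridine, THF, 0 °C to rt
Reagents that add atoms: none
Why: Fluoride cleavage of both primary silyl ethers under buffered, non-basic conditions, so the acetate should neither migrate nor be lost.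

Step 15
Reactants: 26 acetoxy diol
Product: 27 target dialdehyde CNP0113811.6 (1R,8R,9R,10R; 3Z; C5 and C8 cis on C6=C7)
Conditions: (COCl)2, DMSO, CH2Cl2, −78 °C; Et3N, −78 to −40 °C; pH 7 buffer
Reagents that add atoms: none
Why: Swern oxidation; both hydroxyls become alkoxysulfonium ions before the base is added, so neither aldehyde can be trapped as a lactol by its neighbour, as in oxidations of other ene-1,4-diols to enedials. Low temperature and a buffered quench protect the C8 centre and the skipped diene.

## Compound list

1 | propane-1,3-diol | OCCCO | starting material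
2 | 3-hydroxypropyl N,N-diisopropylcarbamate | CC(C)N(C(C)C)C(=O)OCCCO | intermediate
3 | 3-oxopropyl N,N-diisopropylcarbamate | CC(C)N(C(C)C)C(=O)OCCC=O | intermediate
4 | (R)-citronellal | O=CC[C@H](C)CCC=C(C)C | starting material
5 | RAMP, (R)-1-amino-2-(methoxymethyl)pyrrolidine | COC[C@H]1CCCN1N | starting material
6 | (E)-RAMP hydrazone of (R)-citronellal | COC[C@H]1CCCN1/N=C/C[C@H](C)CCC=C(C)C | intermediate
7 | furan-2(5H)-one | O=C1OCC=C1 | starting material
8 | lithium azaenolate of 6 (E C=C) | COC[C@H]1CCCN1[N-]/C=C/[C@H](C)CCC=C(C)C.[Li+] | intermediate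
9 | lithium enolate of the Michael adduct lactone | COC[C@H]1CCCN1/N=C/[C@H]([C@H](C)CCC=C(C)C)[C@@H]1C=C([O-])OC1.[Li+] | intermediate
10 | Michael–aldol adduct, β-hydroxy lactone (8R,9R,10R; C6/C7 mixture) | COC[C@H]1CCCN1/N=C/[C@H]([C@H](C)CCC=C(C)C)[C@@H]1C(C(O)CCOC(=O)N(C(C)C)C(C)C)C(=O)OC1 | intermediate
11 | C6 mesylate of 10 | COC[C@H]1CCCN1/N=C/[C@H]([C@H](C)CCC=C(C)C)[C@@H]1C(C(OS(C)(=O)=O)CCOC(=O)N(C(C)C)C(C)C)C(=O)OC1 | intermediate
12 | (E)-α-alkylidene lactone, RAMP hydrazone at C1 (8R,9R,10R) | COC[C@H]1CCCN1/N=C/[C@H]([C@H](C)CCC=C(C)C)[C@@H]1/C(=C\CCOC(=O)N(C(C)C)C(C)C)C(=O)OC1 | intermediate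
13 | N-methylhydrazonium iodide of 12 | COC[C@H]1CCC[N+]1(C)/N=C/[C@H]([C@H](C)CCC=C(C)C)[C@@H]1/C(=C\CCOC(=O)N(C(C)C)C(C)C)C(=O)OC1.[I-] | intermediate
14 | C1 aldehyde of the (E)-alkylidene lactone (8R,9R,10R) | O=C[C@H]([C@H](C)CCC=C(C)C)[C@@H]1/C(=C\CCOC(=O)N(C(C)C)C(C)C)C(=O)OC1 | intermediate
15 | C1 dimethyl acetal of the (E)-alkylidene lactone (8R,9R,10R) | COC(OC)[C@H]([C@H](C)CCC=C(C)C)[C@@H]1/C(=C\CCOC(=O)N(C(C)C)C(C)C)C(=O)OC1 | intermediate
16 | allylic 1,4-diol with C4 carbamate and C1 acetal (8R,9R,10R) | COC(OC)[C@H]([C@H](C)CCC=C(C)C)[C@@H](CO)/C(CO)=C\CCOC(=O)N(C(C)C)C(C)C | intermediate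
17 | bis-TBS ether with C4 carbamate and C1 acetal (8R,9R,10R) | COC(OC)[C@H]([C@H](C)CCC=C(C)C)[C@@H](CO[Si](C)(C)C(C)(C)C)/C(CO[Si](C)(C)C(C)(C)C)=C\CCOC(=O)N(C(C)C)C(C)C | intermediate
18 | isopropenylboronic acid pinacol ester | CC(=C)B1OC(C)(C)C(C)(C)O1 | starting material
19 | (4S)-α-lithiated carbamate | COC(OC)[C@H]([C@H](C)CCC=C(C)C)[C@@H](CO[Si](C)(C)C(C)(C)C)/C(CO[Si](C)(C)C(C)(C)C)=C\C[C@H]([Li])OC(=O)N(C(C)C)C(C)C | intermediate
20 | lithium boronate complex of 19 and 18 | COC(OC)[C@H]([C@H](C)CCC=C(C)C)[C@@H](CO[Si](C)(C)C(C)(C)C)/C(CO[Si](C)(C)C(C)(C)C)=C\C[C@H]([B-]1(C(C)=C)OC(C)(C)C(C)(C)O1)OC(=O)N(C(C)C)C(C)C.[Li+] | intermediate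
21 | (4R)-allylboronate dimethyl acetal (4R,8R,9R,10R) | COC(OC)[C@H]([C@H](C)CCC=C(C)C)[C@@H](CO[Si](C)(C)C(C)(C)C)/C(CO[Si](C)(C)C(C)(C)C)=C\C[C@@H](B1OC(C)(C)C(C)(C)O1)C(C)=C | intermediate
22 | (4R)-ω-formyl allylboronate, precursor of the key step (4R,8R,9R,10R) | O=C[C@H]([C@H](C)CCC=C(C)C)[C@@H](CO[Si](C)(C)C(C)(C)C)/C(CO[Si](C)(C)C(C)(C)C)=C\C[C@@H](B1OC(C)(C)C(C)(C)O1)C(C)=C | intermediate
23 | pinacol borate ester of 24 | CC1(C)OB(O[C@@H]2C/C(C)=C\C/C=C(/CO[Si](C)(C)C(C)(C)C)[C@H](CO[Si](C)(C)C(C)(C)C)[C@H]2[C@H](C)CCC=C(C)C)OC1(C)C | intermediate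
24 | cyclononadienol, bis-TBS ether (1R,8R,9R,10R; 3Z) | O[C@@H]1C/C(C)=C\C/C=C(/CO[Si](C)(C)C(C)(C)C)[C@H](CO[Si](C)(C)C(C)(C)C)[C@H]1[C@H](C)CCC=C(C)C | intermediate
25 | C1 acetate, bis-TBS ether | CC(=O)O[C@@H]1C/C(C)=C\C/C=C(/CO[Si](C)(C)C(C)(C)C)[C@H](CO[Si](C)(C)C(C)(C)C)[C@H]1[C@H](C)CCC=C(C)C | intermediate
26 | acetoxy diol | CC(=O)O[C@@H]1C/C(C)=C\C/C=C(/CO)[C@H](CO)[C@H]1[C@H](C)CCC=C(C)C | intermediate
27 | CNP0113811.6 | CC(=O)O[C@@H]1C/C(C)=C\C/C=C(/C=O)[C@H](C=O)[C@H]1[C@H](C)CCC=C(C)C | target

## Step count and least certain steps

Total: 15 steps. Longest linear sequence: 14 steps (steps 1, 2 and 4–15, from propane-1,3-diol); the citronellal branch is 13 steps.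

**Step 12 (key step, the one step beyond known chemistry).** The most likely failure is intermolecular allyl transfer (oligomerisation) outrunning the closure, because the effective molarity of a nine-membered ring is low. The second is closure through a boat-like or C9-axial array, which would give the C1 epimer. Slow closure would also give the α-branched aldehyde time to epimerise at C9. The fallback closes the same ring by olefin metathesis at C3=C4, using known reaction types only. It sets out from 17 and returns at 24:
- LiAlH4 (THF, 0 °C to rt) removes the carbamate to give the primary alcohol F1.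
- Dess–Martin periodinane/NaHCO3 gives the β,γ-unsaturated aldehyde F2.
- Ph3P=CH2 (from Ph3PCH3Br and KN(SiMe3)2, −78 °C) gives the terminal alkene F3.
- Wet SiO2/(CO2H)2 frees the C1 aldehyde F4.
- 2-Methylallylboronic acid pinacol ester with a chiral phosphoric acid, (R)-3,3′-bis(2,4,6-triisopropylphenyl)-1,1′-binaphthyl-2,2′-diyl hydrogen phosphate (the antipode being chosen for the 1R carbinol), gives the methallyl carbinol F5 under catalyst control.
- Ring-closing metathesis of F5 with the second-generation Grubbs catalyst (PhMe, high dilution, 80 °C, 1,4-benzoquinone against olefin migration) should give 24.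

**Step 10.** sBuLi may deprotonate elsewhere (the allylic CH2OTBS, or C5), or the boronate complex may fail to rearrange cleanly; either would lower yield or selectivity at C4. The fallback installs boron by allylic substitution instead. It sets out from 17 and returns at 21:
- It passes through alcohol F1 and aldehyde F2 as above.
- A Still–Gennari olefination ((CF3CH2O)2P(O)CH(CH3)CO2CH3, KN(SiMe3)2, 18-crown-6, −78 °C) gives the (Z)-enoate F6.
- iBu2AlH gives the (Z)-allylic alcohol F7.
- ClCO2CH3/pyridine gives the carbonate F8.
- CuCl/KOtBu with the QuinoxP* antipode that delivers 4R and B2pin2 (THF, 0 °C; monovalent copper boryl, γ-selective substitution) should give 21.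

**Step 4.** Facial discrimination at C8 rests on an open transition state and may be poor; proton transfer from the γ-CH2 of 7 to the basic azaenolate may compete with addition. The fallback places C8 under the control of a removable ring substituent. It sets out from 6 (with 3) and returns at 16:
- Azaenolate 8 is added to (5R)-5-[(1R,2S,5R)-menthyloxy]furan-2(5H)-one F9, which accepts nucleophiles anti to the menthyloxy group; trapping with 3 gives the aldol adduct F10.
- Mesylation and DBU give the (E)-alkylidene lactone F11.
- MeI then HCl/pentane gives the aldehyde F12.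
- HC(OMe)3/MeOH/PPTS gives the dimethyl acetal F13 (exchange of menthyloxy for methoxy at the lactol carbon would be harmless).
- iBu2AlH reduces both the carbonyl and the lactol carbon, releasing menthol and giving 16.

**Step 5.** The elimination may give an E/Z mixture, and DBU may deprotonate C5 of the product, leading to loss of the carbamate by 1,4-elimination. The fallback makes C6=C7 by olefination in place of aldol condensation. It sets out from 6 and returns at 12:
- Enolate 9 (from 6, LiN(iPr)2 and 7) is trapped with ClP(OEt)2 and oxidised with H2O2 to the α-phosphono lactone F14.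
- A Horner–Wadsworth–Emmons reaction with 3 (LiCl, DBU, MeCN, 0 °C) should give 12, E-selectively.

## Further compounds

F1 | step 12 | C4 primary alcohol, bis-TBS dimethyl acetal | COC(OC)[C@H]([C@H](C)CCC=C(C)C)[C@@H](CO[Si](C)(C)C(C)(C)C)/C(CO[Si](C)(C)C(C)(C)C)=C\CCO
F2 | step 12 | C4 aldehyde, bis-TBS dimethyl acetal | COC(OC)[C@H]([C@H](C)CCC=C(C)C)[C@@H](CO[Si](C)(C)C(C)(C)C)/C(CO[Si](C)(C)C(C)(C)C)=C\CC=O
F3 | step 12 | C4 terminal alkene, bis-TBS dimethyl acetal | COC(OC)[C@H]([C@H](C)CCC=C(C)C)[C@@H](CO[Si](C)(C)C(C)(C)C)/C(CO[Si](C)(C)C(C)(C)C)=C\CC=C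
F4 | step 12 | C1 aldehyde with C4 terminal alkene | O=C[C@H]([C@H](C)CCC=C(C)C)[C@@H](CO[Si](C)(C)C(C)(C)C)/C(CO[Si](C)(C)C(C)(C)C)=C\CC=C
F5 | step 12 | (1R)-methallyl carbinol, metathesis diene | O[C@H](CC(C)=C)[C@H]([C@H](C)CCC=C(C)C)[C@@H](CO[Si](C)(C)C(C)(C)C)/C(CO[Si](C)(C)C(C)(C)C)=C\CC=C
F6 | step 10 | methyl (Z)-enoate (C2 ester, C3=C4) | COC(OC)[C@H]([C@H](C)CCC=C(C)C)[C@@H](CO[Si](C)(C)C(C)(C)C)/C(CO[Si](C)(C)C(C)(C)C)=C\C/C=C(C)\C(=O)OC
F7 | step 10 | (Z)-allylic alcohol (C2 hydroxyl) | COC(OC)[C@H]([C@H](C)CCC=C(C)C)[C@@H](CO[Si](C)(C)C(C)(C)C)/C(CO[Si](C)(C)C(C)(C)C)=C\C/C=C(C)\CO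
F8 | step 10 | (Z)-allylic methyl carbonate | COC(OC)[C@H]([C@H](C)CCC=C(C)C)[C@@H](CO[Si](C)(C)C(C)(C)C)/C(CO[Si](C)(C)C(C)(C)C)=C\C/C=C(C)\COC(=O)OC
F9 | step 4 | (5R)-5-[(1R,2S,5R)-menthyloxy]furan-2(5H)-one | O=C1C=C[C@H](O[C@@H]2C[C@H](C)CC[C@H]2C(C)C)O1
F10 | step 4 | menthyloxy Michael–aldol adduct (C6/C7 mixture) | COC[C@H]1CCCN1/N=C/[C@H]([C@H](C)CCC=C(C)C)[C@H]1[C@H](O[C@@H]2C[C@H](C)CC[C@H]2C(C)C)OC(=O)C1C(O)CCOC(=O)N(C(C)C)C(C)C
F11 | step 4 | menthyloxy (E)-alkylidene lactone, hydrazone at C1 | COC[C@H]1CCCN1/N=C/[C@H]([C@H](C)CCC=C(C)C)[C@H]1[C@H](O[C@@H]2C[C@H](C)CC[C@H]2C(C)C)OC(=O)/C1=C/CCOC(=O)N(C(C)C)C(C)C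
F12 | step 4 | menthyloxy (E)-alkylidene lactone, C1 aldehyde | O=C[C@H]([C@H](C)CCC=C(C)C)[C@H]1[C@H](O[C@@H]2C[C@H](C)CC[C@H]2C(C)C)OC(=O)/C1=C/CCOC(=O)N(C(C)C)C(C)C
F13 | step 4 | menthyloxy (E)-alkylidene lactone, C1 dimethyl acetal | COC(OC)[C@H]([C@H](C)CCC=C(C)C)[C@H]1[C@H](O[C@@H]2C[C@H](C)CC[C@H]2C(C)C)OC(=O)/C1=C/CCOC(=O)N(C(C)C)C(C)C
F14 | step 5 | α-(diethoxyphosphoryl) lactone, hydrazone at C1 (C7 mixture) | COC[C@H]1CCCN1/N=C/[C@H]([C@H](C)CCC=C(C)C)[C@@H]1C(P(=O)(OCC)OCC)C(=O)OC1
A1 | alternative 1 | acyclic formyl dialkylidenesuccinate | O=CC/C(C)=C\C/C=C(/C(=O)OC)\C(C(=O)OC)=C/[C@H](C)CCC=C(C)C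
A2 | alternative 1 | lactone-bridged cyclononadiene, methyl ester on C7 | O=C1O[C@@H]2C/C(C)=C\C/C=C(/C(=O)OC)[C@H]1[C@H]2[C@H](C)CCC=C(C)C
A3 | alternative 2 | 4,7-dihydroindane with C1=C6 fusion olefin | CC1=CCC2=C(C1)[C@H]([C@H](C)CCC(OC)OC)[C@@H](CO[Si](C)(C)C(C)(C)C)[C@@H]2CO[Si](C)(C)C(C)(C)C
A4 | alternative 2 | (Z)-cyclonon-3-ene-1,6-dione | O=C1C/C(C)=C\CC(=O)[C@@H](CO[Si](C)(C)C(C)(C)C)[C@H](CO[Si](C)(C)C(C)(C)C)[C@H]1[C@H](C)CCC(OC)OC
A5 | alternative 3 | 2-alkylidene-7-alkenyl tetrahydrooxepine (geometry as a chair would require) | CC(C)=CCC[C@@H](C)/C=C1/O[C@@H](C/C=C(C)\C1)/C(CO[Si](C)(C)C(C)(C)C)=C/CO[Si](C)(C)C(C)(C)C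
A6 | alternative 3 | cyclonona-3,6-dienone, bis-TBS ether | O=C1C/C(C)=C\C/C=C(/CO[Si](C)(C)C(C)(C)C)[C@H](CO[Si](C)(C)C(C)(C)C)[C@H]1[C@H](C)CCC=C(C)C
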